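**Retrosynthetic overview**

1. The target is epiafzelechin-(4β→6)-epigallocatechin 3,3'-di-O-gallate. The last disconnections are global hydrogenolysis (twelve O-benzyl groups, three C–Br bonds) and then the interflavan C4–C6 bond, made by Friedel–Crafts union of the C4-methoxy upper electrophile 11 with the C8-blocked lower nucleophile 19.
2. Ring C of the upper unit is built in one oxa-[4+2] that forms O1–C2 and C3–C4 together, from the o-quinone methide of aldehyde 2 and the Z-styryl MIDA boronate 5. The C3–B bond is then oxidised to C3–OH.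
3. Enabling feature: in ring A the phenolic O1 (on C8a) is ortho to the benzylic carbon C4 (on C4a), so O1=C8a–C4a=C4 can be unmasked as a heterodiene. C2 is benzylic to the 4-oxyphenyl ring B, and the C3 oxygen can be carried as boron.
4. The lower unit comes from (−)-epigallocatechin: B-ring ketal, benzylation, C8 bromination, 3-O-galloylation, ketal removal, 3'-O-galloylation.
5. Ring order: rings A and B of both units and ring C of the lower unit come with the building blocks. Ring C of the upper unit is the only ring formed (step 3), followed by union and deprotection.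

Key step: step 3

Assumption: compounds 1, 3, 4, 12 and 16 are taken as catalogue materials, and for the chiral acid of step 3 the antipode that gives the (2S,3R) adduct 8 is meant.

**Route**

Step 1
Reactants: 1 2,4,6-trihydroxybenzaldehyde
Product: 2 2,4-bis(benzyloxy)-6-hydroxybenzaldehyde
Conditions: BnBr (2.1 equiv), K2CO3, DMF, 0 °C → rt
Reagents that add atoms: benzyl bromide, BrCc1ccccc1
Why: Williamson ether synthesis: the ortho OH that is hydrogen-bonded to the formyl oxygen is the least nucleophilic, so with two equivalents of halide the 4-OH and one of the two equivalent ortho OH groups are benzylated and the chelated phenol survives.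

Step 2
Reactants: 3 (Z)-(2-bromoethenyl)boronic acid MIDA ester; 4 [4-(benzyloxy)phenyl]boronic acid
Product: 5 (Z)-{2-[4-(benzyloxy)phenyl]ethenyl}boronic acid MIDA ester
Conditions: Pd(OAc)2 (5 mol %), 2-dicyclohexylphosphino-2',6'-dimethoxybiphenyl (10 mol %), K3PO4 (anhydrous), THF, rt
Reagents that add atoms: none
Why: Suzuki–Miyaura coupling under anhydrous conditions: the sp3-hybridised MIDA boronate does not transmetalate, so only boronic acid 4 couples, and oxidative addition and reductive elimination at the vinyl bromide go with retention, which fixes the Z geometry.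

Step 3
Reactants: 2 2,4-bis(benzyloxy)-6-hydroxybenzaldehyde; 5 (Z)-{2-[4-(benzyloxy)phenyl]ethenyl}boronic acid MIDA ester
Product: 8 [(2S,3R)-5,7-bis(benzyloxy)-2-[4-(benzyloxy)phenyl]-4-methoxychroman-3-yl]boronic acid MIDA ester (2,3-cis; both C4 epimers), via dimethyl acetal 6 (not isolated), via methoxy o-quinone methide 7 (not isolated)
Conditions: HC(OMe)3 (2 equiv), 3,3'-bis(2,4,6-triisopropylphenyl)-1,1'-binaphthyl-2,2'-diyl N-(trifluoromethylsulfonyl)phosphoramide (10 mol %, in the antipode that leads to 8), 4 Å MS, CH2Cl2/MeCN, −40 → −20 °C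
Reagents that add atoms: trimethyl orthoformate, COC(OC)OC
Why: Proposed new method: the chiral acid turns 2 into acetal 6 and then into the methoxy-substituted o-quinone methide 7 (heterodiene O1=C8a–C4a=C4 of ring A, held as a contact ion pair with the chiral phosphoramide anion), which undergoes an inverse-electron-demand oxa-[4+2] (hetero-Diels–Alder) cycloaddition with the Z-alkene of 5; the closest known reactions are the acid-catalysed three-component chroman synthesis from salicylaldehydes, orthoformates and styrenes and the chiral Brønsted acid-catalysed [4+2] cycloadditions of salicylaldehyde-derived o-quinone methides. Ring C is closed in a single 4+2 event (C3–C4 bond leading, O1–C2 bond following), and the regiochemistry is enforced twice, because both the 4-benzyloxyphenyl group and the tetracoordinate C3–B(MIDA) σ-bond (β-boron effect) stabilise positive charge at C2, which makes the boron-bearing C3 the nucleophilic terminus. C2 and C3 are set 2,3-cis because the Z geometry of 5 is transferred suprafacially, and hyperconjugation of the C3–B bond with the developing C2 cation restrains C2–C3 rotation even if the addition is asynchronous. The absolute configuration (2S,3R in 8, spatially identical to 2R,3R once boron is exchanged for oxygen) is set by the chiral counter-anion, which shields one face of 7. C4 is formed as an inconsequential mixture of epimers because this centre is ionised again in step 12. The step needs Z-retention, face selectivity and survival of the acid-labile C4–OMe and C3–B bonds, which the low temperature, the bulky counter-anion and the MIDA cage (no empty p-orbital, hence no Petasis-type alkenyl transfer) are expected to secure.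

Step 4
Reactants: 8 [(2S,3R)-5,7-bis(benzyloxy)-2-[4-(benzyloxy)phenyl]-4-methoxychroman-3-yl]boronic acid MIDA ester
Product: 10 (2R,3R)-5,7-bis(benzyloxy)-2-[4-(benzyloxy)phenyl]-4-methoxychroman-3-ol (2,3-cis; both C4 epimers), via boronic acid 9 (not isolated)
Conditions: NaOH (aq), THF, rt; then H2O2 (30%), 0 °C
Reagents that add atoms: hydrogen peroxide, OO
Why: Boronate oxidation: aqueous hydroxide releases boronic acid 9 from the MIDA cage and hydroperoxide then triggers the 1,2-shift of C3 from boron to oxygen with retention, so the new 3-OH stays cis to the 2-aryl group.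

Step 5
Reactants: 10 (2R,3R)-5,7-bis(benzyloxy)-2-[4-(benzyloxy)phenyl]-4-methoxychroman-3-ol
Product: 11 (2R,3R)-5,7-bis(benzyloxy)-2-[4-(benzyloxy)phenyl]-6,8-dibromo-4-methoxychroman-3-ol (both C4 epimers)
Conditions: NBS (2.05 equiv), CH2Cl2, −40 → 0 °C
Reagents that add atoms: N-bromosuccinimide, O=C1CCC(=O)N1Br
Why: Electrophilic aromatic bromination: C6 and C8 of the phloroglucinol-type ring A are each activated by three oxygen atoms and react far faster than the mono-oxygenated ring B, and the two bromines cap ring A so that 11 cannot later alkylate itself (halogen-capping tactic of oligomeric catechin synthesis).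

Step 6
Reactants: 12 (−)-epigallocatechin
Product: 13 (2R,3R)-2-(7-hydroxy-2,2-diphenyl-1,3-benzodioxol-5-yl)chromane-3,5,7-triol
Conditions: Ph2CCl2 (1.2 equiv), K2CO3, MeCN, rt, Ar
Reagents that add atoms: dichlorodiphenylmethane, ClC(Cl)(c1ccccc1)c1ccccc1
Why: Ketal formation by double O-alkylation: only the vicinal 3',4'-phenols of ring B can close the five-membered 2,2-diphenyl-1,3-benzodioxole, which sets the third B-ring hydroxyl apart; no stereocentre is involved.

Step 7
Reactants: 13 (2R,3R)-2-(7-hydroxy-2,2-diphenyl-1,3-benzodioxol-5-yl)chromane-3,5,7-triol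
Product: 14 (2R,3R)-5,7-bis(benzyloxy)-2-[7-(benzyloxy)-2,2-diphenyl-1,3-benzodioxol-5-yl]chroman-3-ol
Conditions: BnBr (3.3 equiv), K2CO3, DMF, rt
Reagents that add atoms: benzyl bromide, BrCc1ccccc1
Why: Williamson ether synthesis: carbonate deprotonates only the three phenols, so the secondary 3-OH stays free and C2 and C3 are untouched.

Step 8
Reactants: 14 (2R,3R)-5,7-bis(benzyloxy)-2-[7-(benzyloxy)-2,2-diphenyl-1,3-benzodioxol-5-yl]chroman-3-ol
Product: 15 (2R,3R)-5,7-bis(benzyloxy)-2-[7-(benzyloxy)-2,2-diphenyl-1,3-benzodioxol-5-yl]-8-bromochroman-3-ol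
Conditions: NBS (1.0 equiv), CH2Cl2, −78 → −20 °C
Reagents that add atoms: N-bromosuccinimide, O=C1CCC(=O)N1Br
Why: Electrophilic aromatic bromination: C8 of ring A (ortho to O1 and O7, para to O5) is the most reactive and least hindered arene position of 5,7-di-O-benzyl flavan-3-ols, and the bromine blocks it so that the later union must occur at C6.

Step 9
Reactants: 15 (2R,3R)-5,7-bis(benzyloxy)-2-[7-(benzyloxy)-2,2-diphenyl-1,3-benzodioxol-5-yl]-8-bromochroman-3-ol; 16 3,4,5-tris(benzyloxy)benzoic acid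
Product: 17 (2R,3R)-5,7-bis(benzyloxy)-2-[7-(benzyloxy)-2,2-diphenyl-1,3-benzodioxol-5-yl]-8-bromochroman-3-yl 3,4,5-tris(benzyloxy)benzoate
Conditions: N,N'-dicyclohexylcarbodiimide (DCC, 1.5 equiv), 4-(dimethylamino)pyridine (DMAP, cat.), CH2Cl2, rt
Reagents that add atoms: none
Why: Steglich esterification: the DMAP-derived acylpyridinium acylates the only free hydroxyl (the axial 3-OH) with retention at C3.

Step 10
Reactants: 17 (2R,3R)-5,7-bis(benzyloxy)-2-[7-(benzyloxy)-2,2-diphenyl-1,3-benzodioxol-5-yl]-8-bromochroman-3-yl 3,4,5-tris(benzyloxy)benzoate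
Product: 18 (2R,3R)-5,7-bis(benzyloxy)-2-[3-(benzyloxy)-4,5-dihydroxyphenyl]-8-bromochroman-3-yl 3,4,5-tris(benzyloxy)benzoate
Conditions: CF3CO2H/H2O/CH2Cl2 (10:1:90), 0 °C → rt
Reagents that add atoms: none
Why: Acid hydrolysis of the diaryl ketal: protonation and ring opening give an oxocarbenium ion stabilised by two phenyl groups, which is captured by water and collapses to benzophenone and the catechol, while benzyl ethers, the aryl bromide and the alkyl ester should be inert to dilute acid at low temperature.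

Step 11
Reactants: 18 (2R,3R)-5,7-bis(benzyloxy)-2-[3-(benzyloxy)-4,5-dihydroxyphenyl]-8-bromochroman-3-yl 3,4,5-tris(benzyloxy)benzoate; 16 3,4,5-tris(benzyloxy)benzoic acid
Product: 19 (2R,3R)-5,7-bis(benzyloxy)-2-[3-(benzyloxy)-4-hydroxy-5-{[3,4,5-tris(benzyloxy)benzoyl]oxy}phenyl]-8-bromochroman-3-yl 3,4,5-tris(benzyloxy)benzoate
Conditions: 16 (1.0 equiv), DCC (1.05 equiv), DMAP (cat.), CH2Cl2, −20 → 0 °C
Reagents that add atoms: none
Why: Regioselective Steglich esterification: the terminal catechol OH has one ortho neighbour whereas the central OH sits between two oxygen substituents, so the bulky acylpyridinium attacks the terminal OH, and the less crowded terminal ester is also the thermodynamic product should acyl migration occur.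

Step 12
Reactants: 11 (2R,3R)-5,7-bis(benzyloxy)-2-[4-(benzyloxy)phenyl]-6,8-dibromo-4-methoxychroman-3-ol; 19 (2R,3R)-5,7-bis(benzyloxy)-2-[3-(benzyloxy)-4-hydroxy-5-{[3,4,5-tris(benzyloxy)benzoyl]oxy}phenyl]-8-bromochroman-3-yl 3,4,5-tris(benzyloxy)benzoate
Product: 20 (2R,3R)-5,7-bis(benzyloxy)-2-[3-(benzyloxy)-4-hydroxy-5-{[3,4,5-tris(benzyloxy)benzoyl]oxy}phenyl]-6-[(2R,3R,4S)-5,7-bis(benzyloxy)-2-[4-(benzyloxy)phenyl]-6,8-dibromo-3-hydroxychroman-4-yl]-8-bromochroman-3-yl 3,4,5-tris(benzyloxy)benzoate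
Conditions: Me3SiOTf (0.3 equiv), CH2Cl2, −78 → −40 °C
Reagents that add atoms: none
Why: Lewis-acid-mediated Friedel–Crafts union of a flavan C4 electrophile with a flavan nucleophile (standard procyanidin coupling): Me3SiOTf ionises the C4–OMe bond of either epimer to the ring-A-stabilised benzylic cation, C6 of 19 (C8 blocked by bromine) attacks anti to the axial 3-OH of the 2,3-cis electrophile and so sets the 3,4-trans (4β, 4S) centre, and the dibromo cap prevents self-condensation of 11.

Step 13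
Reactants: 20 the protected dimer of step 12
Product: 21 epiafzelechin-(4β→6)-epigallocatechin 3,3'-di-O-gallate (target)
Conditions: H2 (1 atm), Pd(OH)2/C, NaOAc, THF/MeOH/H2O, rt
Reagents that add atoms: none
Why: Catalytic hydrogenolysis: twelve O-benzyl groups are cleaved and three aryl C–Br bonds are reduced in one operation, with acetate buffering the HBr so that the acid-labile interflavan bond and the two gallate esters should survive; no stereocentre is affected.

**Compound list**

1 | 2,4,6-trihydroxybenzaldehyde | O=Cc1c(O)cc(O)cc1O | starting material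
2 | 2,4-bis(benzyloxy)-6-hydroxybenzaldehyde | O=Cc1c(O)cc(OCc2ccccc2)cc1OCc1ccccc1 | intermediate
3 | (Z)-(2-bromoethenyl)boronic acid MIDA (N-methyliminodiacetic acid) ester | C[N+]12CC(=O)O[B-]1(/C=C\Br)OC(=O)C2 | starting material
4 | [4-(benzyloxy)phenyl]boronic acid | OB(O)c1ccc(OCc2ccccc2)cc1 | starting material
5 | (Z)-{2-[4-(benzyloxy)phenyl]ethenyl}boronic acid MIDA ester | C[N+]12CC(=O)O[B-]1(/C=C\c1ccc(OCc3ccccc3)cc1)OC(=O)C2 | intermediate
6 | 3,5-bis(benzyloxy)-2-(dimethoxymethyl)phenol | COC(OC)c1c(O)cc(OCc2ccccc2)cc1OCc1ccccc1 | intermediate (not isolated)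
7 | 3,5-bis(benzyloxy)-6-(methoxymethylidene)cyclohexa-2,4-dien-1-one (alkene geometry open) | COC=C1C(=O)C=C(OCc2ccccc2)C=C1OCc1ccccc1 | intermediate (not isolated)
8 | [(2S,3R)-5,7-bis(benzyloxy)-2-[4-(benzyloxy)phenyl]-4-methoxychroman-3-yl]boronic acid MIDA ester (2,3-cis; C4 left open, both epimers) | COC1c2c(OCc3ccccc3)cc(OCc3ccccc3)cc2O[C@H](c2ccc(OCc3ccccc3)cc2)[C@@H]1[B-]12OC(=O)C[N+]1(C)CC(=O)O2 | intermediate
9 | [(2S,3R)-5,7-bis(benzyloxy)-2-[4-(benzyloxy)phenyl]-4-methoxychroman-3-yl]boronic acid (C4 open) | COC1c2c(OCc3ccccc3)cc(OCc3ccccc3)cc2O[C@H](c2ccc(OCc3ccccc3)cc2)[C@@H]1B(O)O | intermediate (not isolated)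
10 | (2R,3R)-5,7-bis(benzyloxy)-2-[4-(benzyloxy)phenyl]-4-methoxychroman-3-ol (4-methoxy-5,7,4'-tri-O-benzylepiafzelechin; C4 open) | COC1c2c(OCc3ccccc3)cc(OCc3ccccc3)cc2O[C@H](c2ccc(OCc3ccccc3)cc2)[C@@H]1O | intermediate
11 | (2R,3R)-5,7-bis(benzyloxy)-2-[4-(benzyloxy)phenyl]-6,8-dibromo-4-methoxychroman-3-ol (C4 open) | COC1c2c(OCc3ccccc3)c(Br)c(OCc3ccccc3)c(Br)c2O[C@H](c2ccc(OCc3ccccc3)cc2)[C@@H]1O | intermediate
12 | (−)-epigallocatechin, (2R,3R)-2-(3,4,5-trihydroxyphenyl)chromane-3,5,7-triol | Oc1cc([C@H]2Oc3cc(O)cc(O)c3C[C@H]2O)cc(O)c1O | starting material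
13 | (2R,3R)-2-(7-hydroxy-2,2-diphenyl-1,3-benzodioxol-5-yl)chromane-3,5,7-triol | Oc1cc([C@H]2Oc3cc(O)cc(O)c3C[C@H]2O)cc2OC(c3ccccc3)(c3ccccc3)Oc12 | intermediate
14 | (2R,3R)-5,7-bis(benzyloxy)-2-[7-(benzyloxy)-2,2-diphenyl-1,3-benzodioxol-5-yl]chroman-3-ol | c1ccccc1COc1cc([C@H]2Oc3cc(OCc4ccccc4)cc(OCc4ccccc4)c3C[C@H]2O)cc2OC(c3ccccc3)(c3ccccc3)Oc12 | intermediate
15 | (2R,3R)-5,7-bis(benzyloxy)-2-[7-(benzyloxy)-2,2-diphenyl-1,3-benzodioxol-5-yl]-8-bromochroman-3-ol | c1ccccc1COc1cc([C@H]2Oc3c(Br)c(OCc4ccccc4)cc(OCc4ccccc4)c3C[C@H]2O)cc2OC(c3ccccc3)(c3ccccc3)Oc12 | intermediate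
16 | 3,4,5-tris(benzyloxy)benzoic acid | OC(=O)c1cc(OCc2ccccc2)c(OCc2ccccc2)c(OCc2ccccc2)c1 | starting material
17 | (2R,3R)-5,7-bis(benzyloxy)-2-[7-(benzyloxy)-2,2-diphenyl-1,3-benzodioxol-5-yl]-8-bromochroman-3-yl 3,4,5-tris(benzyloxy)benzoate | c1ccccc1COc1cc([C@H]2Oc3c(Br)c(OCc4ccccc4)cc(OCc4ccccc4)c3C[C@H]2OC(=O)c2cc(OCc3ccccc3)c(OCc3ccccc3)c(OCc3ccccc3)c2)cc2OC(c3ccccc3)(c3ccccc3)Oc12 | intermediate
18 | (2R,3R)-5,7-bis(benzyloxy)-2-[3-(benzyloxy)-4,5-dihydroxyphenyl]-8-bromochroman-3-yl 3,4,5-tris(benzyloxy)benzoate | c1ccccc1COc1cc([C@H]2Oc3c(Br)c(OCc4ccccc4)cc(OCc4ccccc4)c3C[C@H]2OC(=O)c2cc(OCc3ccccc3)c(OCc3ccccc3)c(OCc3ccccc3)c2)cc(O)c1O | intermediate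
19 | (2R,3R)-5,7-bis(benzyloxy)-2-[3-(benzyloxy)-4-hydroxy-5-{[3,4,5-tris(benzyloxy)benzoyl]oxy}phenyl]-8-bromochroman-3-yl 3,4,5-tris(benzyloxy)benzoate | c1ccccc1COc1cc([C@H]2Oc3c(Br)c(OCc4ccccc4)cc(OCc4ccccc4)c3C[C@H]2OC(=O)c2cc(OCc3ccccc3)c(OCc3ccccc3)c(OCc3ccccc3)c2)cc(OC(=O)c2cc(OCc3ccccc3)c(OCc3ccccc3)c(OCc3ccccc3)c2)c1O | intermediate
20 | protected dimer: lower unit (2R,3R) as in 19, bonded at C6 to C4 of the (2R,3R,4S)-5,7-bis(benzyloxy)-2-[4-(benzyloxy)phenyl]-6,8-dibromo-3-hydroxychroman-4-yl upper unit (4β, 3,4-trans) | c1ccccc1COc1cc([C@H]2Oc3c(Br)c(OCc4ccccc4)c([C@H]4c5c(OCc6ccccc6)c(Br)c(OCc6ccccc6)c(Br)c5O[C@H](c5ccc(OCc6ccccc6)cc5)[C@@H]4O)c(OCc4ccccc4)c3C[C@H]2OC(=O)c2cc(OCc3ccccc3)c(OCc3ccccc3)c(OCc3ccccc3)c2)cc(OC(=O)c2cc(OCc3ccccc3)c(OCc3ccccc3)c(OCc3ccccc3)c2)c1O | intermediate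
21 | epiafzelechin-(4β→6)-epigallocatechin 3,3'-di-O-gallate; upper unit (2R,3R,4S), lower unit (2R,3R) | O=C(Oc1cc([C@H]2Oc3cc(O)c([C@H]4c5c(O)cc(O)cc5O[C@H](c5ccc(O)cc5)[C@@H]4O)c(O)c3C[C@H]2OC(=O)c2cc(O)c(O)c(O)c2)cc(O)c1O)c1cc(O)c(O)c(O)c1 | target

**Step count and risks**

Total step count: 13. Longest linear sequence: 8 steps (steps 6–13, from 12 to 21); the upper branch contributes 6 steps in line (steps 1 or 2, then 3, 4, 5, 12, 13).

Steps most likely to fail:

Step 3 (proposed new method). The cis-disubstituted alkene may add too slowly to the stabilised quinone methide. The acid may isomerise the Z-alkene before ring closure, which would erode the 2,3-cis relationship. The counter-anion may give insufficient face selectivity. Re-ionisation at C4 may be followed by loss of boron. The fallback makes the same two bonds by known chemistry and sets out from 2 and 5. Aqueous NaOH in THF releases (Z)-{2-[4-(benzyloxy)phenyl]ethenyl}boronic acid F1 from 5. Heating F1 with 2 and catalytic dibenzylamine in dioxane (Petasis-type alkenyl transfer to the iminium carbon, amine loss, oxa-6π-electrocyclisation of the resulting dienone) gives racemic 5,7-bis(benzyloxy)-2-[4-(benzyloxy)phenyl]-2H-chromene F2. Epoxidation with dimethyldioxirane anti to the 2-aryl group and opening of the epoxide at C4 by methanol give the 2,3-trans-3,4-trans alcohol rac-(2R,3S,4R)-5,7-bis(benzyloxy)-2-[4-(benzyloxy)phenyl]-4-methoxychroman-3-ol F3. Dess–Martin oxidation gives the ketone rac-(2R,4R)-5,7-bis(benzyloxy)-2-[4-(benzyloxy)phenyl]-4-methoxychroman-3-one F4. Reduction with LiBH(sec-Bu)3 from the face opposite the 2-aryl group inverts C3 and comes back to the route at 10, as the racemate of one C4 epimer. The antipodal upper unit then gives a diastereomeric dimer in step 12, which is removed by chromatography at the stage of 20.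

Step 11. Acylation may occur at the flanked central OH, both phenols may be acylated, or the ester may migrate. The fallback replaces selective acylation by exhaustive acylation and selective unmasking, and sets out from 18. Excess 16 with DCC and DMAP gives the tri-ester (2R,3R)-5,7-bis(benzyloxy)-2-[3-(benzyloxy)-4,5-bis{[3,4,5-tris(benzyloxy)benzoyl]oxy}phenyl]-8-bromochroman-3-yl 3,4,5-tris(benzyloxy)benzoate F5. One equivalent of hydrazine acetate in DMF at 0 °C should then cleave the most crowded and most activated aryl ester, the central one flanked by two oxygen substituents (the behaviour known for peracylated gallates), which comes back to the route at 19.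

Step 13. Reduction of the three hindered aryl bromides may lag behind debenzylation, which would leave the free polyphenol on the catalyst for long times and invite acyl migration and acid-promoted interflavan cleavage. The fallback separates the two reductions and sets out from 20. Radical hydrodebromination (Bu3SnH, azobisisobutyronitrile, toluene, 80 °C) gives the bromine-free dodeca-O-benzyl dimer F6. Neutral hydrogenolysis of F6 over Pd(OH)2/C comes back to the route at 21.

Further compounds
F1 | step 3 | (Z)-{2-[4-(benzyloxy)phenyl]ethenyl}boronic acid | OB(O)/C=C\c1ccc(OCc2ccccc2)cc1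
F2 | step 3 | 5,7-bis(benzyloxy)-2-[4-(benzyloxy)phenyl]-2H-chromene (racemic) | c1ccccc1COc1ccc(cc1)C1C=Cc2c(OCc3ccccc3)cc(OCc3ccccc3)cc2O1
F3 | step 3 | rac-(2R,3S,4R)-5,7-bis(benzyloxy)-2-[4-(benzyloxy)phenyl]-4-methoxychroman-3-ol (one enantiomer drawn) | CO[C@@H]1c2c(OCc3ccccc3)cc(OCc3ccccc3)cc2O[C@H](c2ccc(OCc3ccccc3)cc2)[C@H]1O
F4 | step 3 | rac-(2R,4R)-5,7-bis(benzyloxy)-2-[4-(benzyloxy)phenyl]-4-methoxychroman-3-one (one enantiomer drawn) | CO[C@@H]1c2c(OCc3ccccc3)cc(OCc3ccccc3)cc2O[C@H](c2ccc(OCc3ccccc3)cc2)C1=O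
F5 | step 11 | (2R,3R)-5,7-bis(benzyloxy)-2-[3-(benzyloxy)-4,5-bis{[3,4,5-tris(benzyloxy)benzoyl]oxy}phenyl]-8-bromochroman-3-yl 3,4,5-tris(benzyloxy)benzoate | c1ccccc1COc1cc([C@H]2Oc3c(Br)c(OCc4ccccc4)cc(OCc4ccccc4)c3C[C@H]2OC(=O)c2cc(OCc3ccccc3)c(OCc3ccccc3)c(OCc3ccccc3)c2)cc(OC(=O)c2cc(OCc3ccccc3)c(OCc3ccccc3)c(OCc3ccccc3)c2)c1OC(=O)c1cc(OCc2ccccc2)c(OCc2ccccc2)c(OCc2ccccc2)c1
F6 | step 13 | bromine-free dodeca-O-benzyl dimer (20 with H in place of the three Br; 4β-linked, same configuration) | c1ccccc1COc1cc([C@H]2Oc3cc(OCc4ccccc4)c([C@H]4c5c(OCc6ccccc6)cc(OCc6ccccc6)cc5O[C@H](c5ccc(OCc6ccccc6)cc5)[C@@H]4O)c(OCc4ccccc4)c3C[C@H]2OC(=O)c2cc(OCc3ccccc3)c(OCc3ccccc3)c(OCc3ccccc3)c2)cc(OC(=O)c2cc(OCc3ccccc3)c(OCc3ccccc3)c(OCc3ccccc3)c2)c1O
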